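**Retrosynthetic overview**
1. 18 ⇒ Heck disconnection of the diene C–C bond next to the butenolide: alkenyl bromide 14 + 4-vinylbutenolide 17 (ring B, the butenolide, is bought as 15).
2. 14 ⇒ key step, a radical [3+2] carbo-lactonisation of α-bromo acid 12 with 4-methylpenta-1,3-diene 13; it forms C3–C4 and C5–O of ring A, the (R) centre and the Z-alkylidene in one operation.
3. 12 ⇒ aldehyde 9 + methyl tribromoacetate 10 (CrCl2 bromo-olefination, then hydrolysis).
4. 9 ⇒ Johnson–Claisen of carbinol 5 with orthoacetate 6 (E-trisubstituted alkene); 5 ⇒ Negishi carboalumination/bromination of enynol 3; 3 ⇒ pent-4-ynal 1 + isopropenyl Grignard reagent 2.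
5. Ring order: ring B is present from the start; ring A is closed in step 7.

Assumption: 1, 2, 6, 10, 13, 15 and 16 are bought; which antipode of the bisoxazoline ligand gives (R) in step 7 must be fixed by experiment.

**Step 1**
Reactants: 1 pent-4-ynal; 2 isopropenylmagnesium bromide
Product: 3 rac-2-methylhept-1-en-6-yn-3-ol
Conditions: THF, −78 °C; then sat. aq. NH4Cl
Reagents that add atoms: none
Why: Grignard 1,2-addition to the aldehyde is far faster at −78 °C than deprotonation of the terminal alkyne, and the racemic carbinol centre made here is erased in step 3.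

**Step 2**
Reactants: 3 rac-2-methylhept-1-en-6-yn-3-ol
Product: 5 rac-(6E)-7-bromo-2,6-dimethylhepta-1,6-dien-3-ol, via alkenylalane 4 (not isolated)
Conditions: Me3Al (3.5 equiv), Cp2ZrCl2 (25 mol%), CH2Cl2, 0 °C to rt; then NBS (3 equiv), THF, −30 °C; then aq. potassium sodium tartrate
Reagents that add atoms: trimethylaluminum C[Al](C)C; N-bromosuccinimide O=C1CCC(=O)N1Br
Why: Negishi zirconium-catalysed carboalumination adds Me and Al syn across the terminal alkyne with Me on the internal carbon (the hydroxyl is masked in the flask as its dimethylaluminium alkoxide), and bromodealumination with NBS goes with retention to give the E alkenyl bromide.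

**Step 3**
Reactants: 5 rac-(6E)-7-bromo-2,6-dimethylhepta-1,6-dien-3-ol; 6 trimethyl orthoacetate
Product: 8 methyl (4E,8E)-9-bromo-4,8-dimethylnona-4,8-dienoate, via ketene acetal 7 (not isolated)
Conditions: 6 (6 equiv), EtCO2H (10 mol%), xylene, 125 °C, MeOH distilled off
Reagents that add atoms: none
Why: Johnson–Claisen orthoester rearrangement through a chair transition state with the side chain equatorial (no 1,3-diaxial clash with OMe) gives the E trisubstituted alkene (>95:5) and removes the racemic carbinol centre.

**Step 4**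
Reactants: 8 methyl (4E,8E)-9-bromo-4,8-dimethylnona-4,8-dienoate
Product: 9 (4E,8E)-9-bromo-4,8-dimethylnona-4,8-dienal
Conditions: i-Bu2AlH (1.05 equiv), CH2Cl2, −78 °C; then aq. potassium sodium tartrate
Reagents that add atoms: none
Why: partial ester reduction with one equivalent of diisobutylaluminum hydride at −78 °C stops at the aluminium hemiacetal, which gives the aldehyde on work-up while the alkenyl bromide and alkenes are untouched.

**Step 5**
Reactants: 9 (4E,8E)-9-bromo-4,8-dimethylnona-4,8-dienal; 10 methyl tribromoacetate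
Product: 11 methyl (2Z,6E,10E)-2,11-dibromo-6,10-dimethylundeca-2,6,10-trienoate
Conditions: CrCl2 (5 equiv), 10 (1.5 equiv), THF, rt
Reagents that add atoms: none
Why: CrCl2-mediated Reformatsky-type addition of the tribromoacetate to the aldehyde followed by chromium-induced reductive β-elimination (Takai–Falck-type halo-olefination) gives the α-bromoacrylate in one flask, divalent chromium without nickel leaves the alkenyl bromide alone, and the Z geometry formed does not matter because it is lost in the vinyl radical of step 7.

**Step 6**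
Reactants: 11 methyl (2Z,6E,10E)-2,11-dibromo-6,10-dimethylundeca-2,6,10-trienoate
Product: 12 (2Z,6E,10E)-2,11-dibromo-6,10-dimethylundeca-2,6,10-trienoic acid
Conditions: LiOH (3 equiv), THF/H2O 3:1, 0 °C to rt; then 1 M HCl
Reagents that add atoms: lithium hydroxide [Li+].[OH-]
Why: saponification of the methyl ester under conditions mild enough that the α-bromoacrylate neither adds hydroxide nor loses HBr.

**Step 7 (key step)**
Reactants: 12 (2Z,6E,10E)-2,11-dibromo-6,10-dimethylundeca-2,6,10-trienoic acid; 13 4-methylpenta-1,3-diene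
Product: 14 (3Z,5R)-3-[(4E,8E)-9-bromo-4,8-dimethylnona-4,8-dien-1-ylidene]-5-(2-methylprop-1-en-1-yl)oxolan-2-one
Conditions: Cu(MeCN)4PF6 (10 mol%), tBu-Box (12 mol%, used as whichever enantiomer delivers the (R) lactone), Ir(ppy)3 (1 mol%), KHCO3 (1.2 equiv), 13 (20 equiv), EtOAc/MeCN 4:1, 450 nm LEDs, 0 °C
Reagents that add atoms: none
Why: Proposed new method: a photoinduced copper-catalysed enantioselective radical carbo-lactonisation of a 1,3-diene, in which excited Ir(ppy)3 reduces the activated C2–Br bond of the copper-bound acid (the unactivated alkenyl bromide at C11 is roughly 1 V harder to reduce) to a linear α-carboxy vinyl π-radical that adds to the unsubstituted CH2 terminus of 13 from the side of the small β-hydrogen, which places the chain cis to the carbonyl (Z), and the resulting 1,1-dimethylallyl radical is captured by the chiral bisoxazoline divalent copper carboxylate and closes ring A by C–O reductive elimination from trivalent copper at the secondary allyl terminus, which sets C5 as R under ligand control, while any allyl bromide formed by bromine transfer is re-opened by monovalent copper; the closest known reactions are the copper/bisoxazoline-catalysed enantioselective radical oxyfunctionalisation of alkenoic acids to lactones, the photoinduced copper-catalysed asymmetric carbo-acyloxylation of 1,3-dienes, the Mn(OAc)3-type oxidative radical lactonisation of dienes and the photoredox generation of vinyl radicals from α-bromo enones.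

**Step 8**
Reactants: 15 4-bromofuran-2(5H)-one; 16 potassium vinyltrifluoroborate
Product: 17 4-ethenylfuran-2(5H)-one
Conditions: PdCl2(dppf) (3 mol%), Cs2CO3 (3 equiv), THF/H2O 9:1, 60 °C; used fresh
Reagents that add atoms: none
Why: Suzuki–Miyaura coupling, with fast oxidative addition at the β-bromo enoate (a vinylogous acyl bromide), gives the 4-vinylbutenolide, which is used at once because it slowly dimerises.

**Step 9**
Reactants: 14 (3Z,5R)-3-[(4E,8E)-9-bromo-4,8-dimethylnona-4,8-dien-1-ylidene]-5-(2-methylprop-1-en-1-yl)oxolan-2-one; 17 4-ethenylfuran-2(5H)-one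
Product: 18 (3Z,5R)-3-[(4E,8E,10E)-4,8-dimethyl-11-(5-oxo-2,5-dihydrofuran-3-yl)undeca-4,8,10-trien-1-ylidene]-5-(2-methylprop-1-en-1-yl)oxolan-2-one (CNP0187251.2)
Conditions: Pd(OAc)2 (5 mol%), P(o-tol)3 (10 mol%), NaHCO3 (2.5 equiv), Bu4NCl (1 equiv), 17 (2 equiv), DMF, 60–70 °C, dark
Reagents that add atoms: none
Why: Heck reaction in which oxidative addition to the alkenyl bromide goes with retention, insertion takes place at the terminal CH2 of the vinylbutenolide and syn β-hydride elimination gives the new E alkene, so the E,E-diene is formed without touching the stereocentre or the Z-alkylidene.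

**Compound list**
1 | pent-4-ynal | C#CCCC=O | starting material
2 | isopropenylmagnesium bromide (prop-1-en-2-ylmagnesium bromide) | CC(=C)[Mg]Br | starting material
3 | rac-2-methylhept-1-en-6-yn-3-ol | C=C(C)C(O)CCC#C | intermediate
4 | rac-dimethylaluminium (6E)-7-(dimethylalumanyl)-2,6-dimethylhepta-1,6-dien-3-olate (alkenylalane) | C=C(C)C(O[Al](C)C)CC/C(C)=C/[Al](C)C | intermediate
5 | rac-(6E)-7-bromo-2,6-dimethylhepta-1,6-dien-3-ol | C=C(C)C(O)CC/C(C)=C/Br | intermediate
6 | trimethyl orthoacetate (1,1,1-trimethoxyethane) | CC(OC)(OC)OC | starting material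
7 | rac-(6E)-7-bromo-3-[(1-methoxyethenyl)oxy]-2,6-dimethylhepta-1,6-diene (ketene acetal) | C=C(OC)OC(CC/C(C)=C/Br)C(C)=C | intermediate
8 | methyl (4E,8E)-9-bromo-4,8-dimethylnona-4,8-dienoate | COC(=O)CC/C(C)=C/CC/C(C)=C/Br | intermediate
9 | (4E,8E)-9-bromo-4,8-dimethylnona-4,8-dienal | O=CCC/C(C)=C/CC/C(C)=C/Br | intermediate
10 | methyl tribromoacetate | COC(=O)C(Br)(Br)Br | starting material
11 | methyl (2Z,6E,10E)-2,11-dibromo-6,10-dimethylundeca-2,6,10-trienoate | COC(=O)/C(Br)=C/CC/C(C)=C/CC/C(C)=C/Br | intermediate
12 | (2Z,6E,10E)-2,11-dibromo-6,10-dimethylundeca-2,6,10-trienoic acid | OC(=O)/C(Br)=C/CC/C(C)=C/CC/C(C)=C/Br | intermediate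
13 | 4-methylpenta-1,3-diene | C=CC=C(C)C | starting material
14 | (3Z,5R)-3-[(4E,8E)-9-bromo-4,8-dimethylnona-4,8-dien-1-ylidene]-5-(2-methylprop-1-en-1-yl)oxolan-2-one | CC(C)=C[C@H]1C/C(=C/CC/C(C)=C/CC/C(C)=C/Br)C(=O)O1 | intermediate
15 | 4-bromofuran-2(5H)-one | O=C1C=C(Br)CO1 | starting material
16 | potassium vinyltrifluoroborate | C=C[B-](F)(F)F.[K+] | starting material
17 | 4-ethenylfuran-2(5H)-one | C=CC1=CC(=O)OC1 | intermediate
18 | (3Z,5R)-3-[(4E,8E,10E)-4,8-dimethyl-11-(5-oxo-2,5-dihydrofuran-3-yl)undeca-4,8,10-trien-1-ylidene]-5-(2-methylprop-1-en-1-yl)oxolan-2-one | CC(C)=C[C@H]1C/C(=C/CC/C(C)=C/CC/C(C)=C/C=C/C2=CC(=O)OC2)C(=O)O1 | target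

**Step count**
Total: 9 steps. Longest linear sequence: 8 steps (steps 1–7, then 9); step 8 is a one-step side branch.

**Three steps most likely to fail**

Step 7. The method is new: the enantioselectivity, the Z/E ratio at the alkylidene and a competing 6-endo cyclisation of the vinyl radical onto the C6=C7 alkene are all untested. The fallback is a non-radical chiral-pool olefination that sets out from aldehyde 9 and comes back at 14. Bought (R)-5-(hydroxymethyl)oxolan-2-one F1 is oxidised with Dess–Martin periodinane in CH2Cl2 to (R)-5-oxooxolane-2-carbaldehyde F2. F2 is used at once in a Wittig reaction with isopropylidenetriphenylphosphorane (i-PrPPh3I, n-BuLi, THF, −78 °C) to give (R)-5-(2-methylprop-1-en-1-yl)oxolan-2-one F3. Lithium diisopropylamide (2.2 equiv) and then bis(2,2,2-trifluoroethyl) phosphorochloridate convert F3 into (5R)-3-[bis(2,2,2-trifluoroethoxy)phosphoryl]-5-(2-methylprop-1-en-1-yl)oxolan-2-one F4. Still–Gennari olefination of 9 with F4 (potassium hexamethyldisilazide, 18-crown-6, THF, −78 °C) then gives 14 with the chain cis to the carbonyl; the Z-selectivity of this lactone phosphonate is expected by analogy with α-substituted trifluoroethyl phosphonoacetates and would need to be confirmed.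

Step 9. The alkenyl bromide needs 60–70 °C, 17 dimerises or polymerises, and a palladium hydride could isomerise the exocyclic alkene of 14. The fallback is a Stille union that avoids 17; it sets out from 15, uses 14 and comes back at 18. Compound 15 is mono-coupled with (E)-1,2-bis(tributylstannyl)ethene (Pd(PPh3)4, toluene, 80 °C) to give (E)-4-[2-(tributylstannyl)ethenyl]furan-2(5H)-one F5. F5 is then joined to 14 under mild Stille conditions (Pd2(dba)3, AsPh3, CuI, NMP, 40 °C) with retention at both alkenes.

Step 2. Carboalumination and NBS quench are run on a free isopropenyl carbinol, where excess Me3Al and bromination of the 1,1-disubstituted alkene can cost yield. The fallback moves the alkyne functionalisation ahead of the Grignard addition; it sets out from 2 and comes back at 5. Bought pent-4-yn-1-ol F6 is carboaluminated and brominated (Me3Al, Cp2ZrCl2; then NBS) to (E)-5-bromo-4-methylpent-4-en-1-ol F7. F7 is oxidised (SO3·pyridine, DMSO, Et3N) to (E)-5-bromo-4-methylpent-4-enal F8, and addition of 2 to F8 (THF, −78 °C) gives 5.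

**Further compounds**
F1 | step 7 | (R)-5-(hydroxymethyl)oxolan-2-one | OC[C@H]1CCC(=O)O1
F2 | step 7 | (R)-5-oxooxolane-2-carbaldehyde | O=C[C@H]1CCC(=O)O1
F3 | step 7 | (R)-5-(2-methylprop-1-en-1-yl)oxolan-2-one | CC(C)=C[C@H]1CCC(=O)O1
F4 | step 7 | (5R)-3-[bis(2,2,2-trifluoroethoxy)phosphoryl]-5-(2-methylprop-1-en-1-yl)oxolan-2-one | CC(C)=C[C@H]1CC(C(=O)O1)P(=O)(OCC(F)(F)F)OCC(F)(F)F
F5 | step 9 | (E)-4-[2-(tributylstannyl)ethenyl]furan-2(5H)-one | CCCC[Sn](CCCC)(CCCC)/C=C/C1=CC(=O)OC1
F6 | step 2 | pent-4-yn-1-ol | C#CCCCO
F7 | step 2 | (E)-5-bromo-4-methylpent-4-en-1-ol | OCCC/C(C)=C/Br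
F8 | step 2 | (E)-5-bromo-4-methylpent-4-enal | O=CCC/C(C)=C/Br
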